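**Proposed synthesis of CNP0168406.2, the (2R)-flavanone–flavone biaryl (naringenin C6 joined to luteolin C6')**

## Analysis of the target

The target joins two C15 flavonoid units through one biaryl bond: a (2R)-5,7,4'-trihydroxyflavanone and a 5,7,3',4'-tetrahydroxyflavone, linked from C6 of the flavanone ring A to C6' of the flavone's catechol ring B. The only stereocentre is C2 of the flavanone. It is benzylic, carries the ring oxygen and sits β to the C4 ketone, so base can open the ring to the 2'-hydroxychalcone and erase it. Seven free phenols, a catechol and two phloroglucinol-type rings make the final compound prone to oxidation and rule out harsh deprotection. The biaryl bond lies between two electron-rich rings and has three ortho substituents (two oxygens and the chromenyl group). The flavanone must be annulated on the correct side of its ring A, because the 6-linked and 8-linked isomers differ only in which oxygen becomes O1. Two structural features carry the plan. First, in the flavone half the atoms C2, C3, C4, C4a, C5, C6, C7, C8 and C8a form nine contiguous carbons with oxygen on every second one, ending at C1' of the catechol ring. This is the pattern of a linear poly-β-carbonyl chain, so ring A of the flavone can be folded from an open chain. Second, flavanone C6 lies on the local symmetry axis of its phloroglucinol ring (between C5–O and C7–O, para to O1), so that ring can be carried as a two-fold symmetric aryl unit until the flavanone is built.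

## Retrosynthetic reasoning

Target 30 is traced to its heptabenzyl ether 29 by cutting seven O–benzyl bonds. With every phenol masked in the same way, one neutral hydrogenolysis ends the synthesis and no base touches C2 once it exists.

In 29 the C2–aryl bond of the flavanone is cut, giving chromone 27 and boronic acid 28. This places the stereocentre in the last C–C bond, set by a chiral catalyst on an achiral substrate. The second enone of 27 is the flavone, which is β,β-disubstituted and should not compete, so no extra protection is needed. The forward reaction is an enantioselective 1,4-arylation of a 2-unsubstituted chromone.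

The chromone ring of 27 is opened at O1–C2 and C2–C3, leading to the ortho-hydroxyacetophenone 25, with C2 coming from a one-carbon amide acetal. The acetyl group of 25 is removed via the aryl iodide 23, which comes from phenol 22. In 22 the two positions ortho to the hydroxyl are equivalent and the para position is the biaryl carbon. Ortho-functionalisation can therefore only lead to the 6-linked flavanone. The iodide/alkoxyvinyl-tin route to the acetyl group avoids Lewis-acid acylation in a molecule with six benzyl ethers.

Phenol 22 comes from allyl ether 21, and 21 from the dihydroxyflavone 20 by benzylation. The allyl group marks the one oxygen that will become O1 of the flavanone, and the flavone 5- and 7-hydroxyls are benzylated before it is removed, so the phenol of 22 is unique.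

Flavone 20 is opened at O1–C2 to the 1,3-diketone 19. Because the trihydroxyphenyl ring of 19 is symmetric, either ortho hydroxyl gives the same flavone.

In 19 the C4a–C5 bond of the flavone ring A is cut, unfolding the phloroglucinol ring into the tetraketo ester 18. This is the central disconnection: it replaces the preparation and selective protection of a phloroglucinol ketone by a chain whose oxygen pattern already matches ring A. The forward reaction must acylate a chain carbon with the ester (Claisen mode) in preference to the aldol closures open to the same chain.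

Ester 18 is traced through acid 17 to tetraketone 16 by removing the terminal carboxyl carbon. Tetraketone 16 is cut between the aryl ketone carbon and the adjacent methylene into biaryl ester 13 and triketone 15. Both forward bonds use the same logic: in a polyanion the terminal carbanion is formed last and reacts first.

Ester 13 is cut at the biaryl bond into aryl bromide 7 and bromo ester 10. The bromide of 10 is activated by the ortho ester, and the aryl metal from 7 is symmetric, so the coupling raises no regiochemical question.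

Bromide 7 goes back to 2-bromoresorcinol 1: the third oxygen is introduced at the only unhindered C–H bond by borylation and oxidation, carried out on silyl ethers because benzyl groups would offer competing aromatic C–H bonds. Bromo ester 10 comes from methyl 3,4-dihydroxybenzoate 8, and triketone 15 from the pyranone 14.

## Alternatives that were turned down

Alternative 1: The catechol ring is disconnected at two adjacent positions, the biaryl bond and the bond to the future flavone C2, treating it as an aryne. In the forward step Grignard reagent A3 adds to the symmetric aryne released from dibromide A2 with magnesium, and the resulting 2-biaryl Grignard is carboxylated to acid A1. In its favour, two bonds form in one flask, the aryne is symmetric, and no palladium is present, so a silyl ether can mark the para oxygen. Against it, the hindered Grignard A3 must intercept a transient aryne faster than the product Grignard adds to a second aryne, and the rate of aryne release from A2 is hard to match to that. More important, A1 only reaches the stage of ester 13; the flavone rings still have to be made. On the biaryl bond it is at least as short as the coupling of 7 with 10. It does not, however, address the construction of the flavone nucleus, which is what the chain-folding plan supplies.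

Alternative 2: The flavanone ring C is disconnected at C4–C4a, with the C2–O1 ether and the stereocentre already in place. Acid A5, a (3R)-3-aryloxy-3-arylpropanoic acid built on phenol 22, is activated as a mixed anhydride and acylates ring A ortho to the ether oxygen to give A4. In its favour, the two ortho positions are equivalent, no separate ortho-acylation is needed, and the stereocentre could come from a well-established asymmetric reduction followed by etherification with inversion. Against it, the C2–O1 bond is a benzylic aryl ether next to a para-oxygenated ring. Under acidic acylation it can ionise or eliminate to a cinnamic acid and phenol 22, which destroys the configuration. The etherification of a secondary benzylic alcohol with a hindered phenol is also prone to partial loss of stereochemical integrity. It is shorter than steps 16 to 19 of the chosen route and needs no chiral metal catalyst. The chosen endgame instead sets C2 last, under near-neutral conditions and by catalyst control. Alternative 2 also depends on the same phenol 22, so it offers nothing for the earlier part of the synthesis.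

Alternative 3: The flavone is disconnected at C2–C3 and O1–C2. The dianion of acetophenone A8 opens the lactone carbonyl of the benzo[c]chromenone A7, and acid work-up closes the pyranone to give flavone A6, which one benzylation would convert into 21. In its favour, it is convergent and short, the lactone activates the hindered carboxyl group, and the ring-forming event is a predictable Claisen-type acylation. On step count and on predictability of ring formation it is stronger than the chosen strategy. Against it, the released phenoxide can re-close the lactone, so the acylation is reversible until the diketone is deprotonated, and a selectively protected phloroglucinol ketone has to be supplied as a separate building block. The chosen strategy instead derives all of flavone ring A, C4, C3 and C2 from one C7 triketone and one carboxylation, and keeps the phloroglucinol ring symmetric at the moment it is formed. The acylation logic of alternative 3 is kept in reserve as the fallback for the key step.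

Key step: step 12

## Route

Remark on the chemistry (assumption): the target carries no descriptor for the biaryl axis. It is assumed to rotate freely enough in the heptaphenol that only C2 needs to be controlled; intermediates from 23 onward may exist as slowly interconverting rotamers. Methyl 3,4-dihydroxybenzoate is used as the commercial ester of 3,4-dihydroxybenzoic acid.

Step 1
Reactants: 1 2-bromoresorcinol (2-bromobenzene-1,3-diol)
Product: 2 2-bromo-1,3-bis(tert-butyldimethylsilyloxy)benzene
Conditions: TBSCl (2.4 equiv), imidazole, DMF, rt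
Reagents that add atoms: tert-butyldimethylsilyl chloride, CC(C)(C)[Si](C)(C)Cl
Why: Silylation of both phenols; silyl ethers are used here because, unlike benzyl ethers, they offer no unhindered aromatic C–H bond to compete in the borylation of step 2.

Step 2
Reactants: 2 bis-silyl ether
Product: 4 4-bromo-3,5-bis(tert-butyldimethylsilyloxy)phenol, via aryl pinacolboronate 3 (not isolated)
Conditions: [Ir(OMe)(cod)]2 (1.5 mol %), 4,4'-di-tert-butyl-2,2'-bipyridine (3 mol %), B2pin2 (0.6 equiv), THF, 80 °C; then Oxone (2KHSO5·KHSO4·K2SO4), acetone/H2O, rt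
Reagents that add atoms: bis(pinacolato)diboron, CC1(C)OB(OC1(C)C)B1OC(C)(C)C(C)(C)O1 (boron is kept only in 3); potassium peroxymonosulfate, [K+].[O-]S(=O)(=O)OO (phenol oxygen of 4)
Why: Iridium-catalysed C–H borylation is sterically governed and should take the only C–H bond of 2 without an ortho substituent (C5, para to bromine); ipso-hydroxylation of the boronate in the same flask gives the phenol, and the aryl bromide is tolerated.

Step 3
Reactants: 4 phenol
Product: 5 5-(allyloxy)-2-bromo-1,3-bis(tert-butyldimethylsilyloxy)benzene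
Conditions: allyl alcohol, PPh3, DIAD, THF, 0 °C → rt
Reagents that add atoms: allyl alcohol (prop-2-en-1-ol), C=CCO
Why: Mitsunobu etherification of the unhindered phenol under neutral conditions, which avoids the silyl scrambling a phenoxide could cause.

Step 4
Reactants: 5 allyl ether
Product: 7 5-(allyloxy)-1,3-bis(benzyloxy)-2-bromobenzene, via 5-(allyloxy)-2-bromobenzene-1,3-diol 6 (not isolated)
Conditions: KF, BnBr (2.5 equiv), DMF, rt → 40 °C
Reagents that add atoms: benzyl bromide, BrCc1ccccc1
Why: Fluoride cleaves the aryl silyl ethers and the phenoxides are benzylated in the same flask (one-pot desilylation and Williamson etherification); the allyl ether and aryl bromide are inert.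

Step 5
Reactants: 8 methyl 3,4-dihydroxybenzoate
Product: 9 methyl 3,4-bis(benzyloxy)benzoate
Conditions: BnBr, K2CO3, DMF, 60 °C
Reagents that add atoms: benzyl bromide, BrCc1ccccc1
Why: Williamson etherification of both catechol hydroxyls.

Step 6
Reactants: 9 dibenzyl ether
Product: 10 methyl 4,5-bis(benzyloxy)-2-bromobenzoate
Conditions: Br2 (1.05 equiv), NaOAc, AcOH, rt
Reagents that add atoms: bromine, BrBr
Why: Electrophilic aromatic bromination para to the 3-alkoxy group and ortho to the ester, the position at which 3,4-dialkoxybenzoates are known to brominate; the benzyl rings are far less activated.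

Step 7
Reactants: 7 aryl bromide; 10 bromo ester
Product: 13 methyl 2-[4-(allyloxy)-2,6-bis(benzyloxy)phenyl]-4,5-bis(benzyloxy)benzoate, via aryllithium 11 (not isolated), via arylzinc chloride 12 (not isolated)
Conditions: 7, n-BuLi, THF, −78 °C; ZnCl2, −78 °C → rt; then 10, Pd2(dba)3 (2 mol %), RuPhos (8 mol %), THF, 65 °C
Reagents that add atoms: n-butyllithium, [Li]CCCC (lithium in 11 only); zinc chloride, Cl[Zn]Cl (zinc and chloride in 12 only)
Why: Bromine–lithium exchange, transmetalation to zinc and Negishi coupling; the bulky dialkylbiarylphosphine supports oxidative addition to the ester-activated bromide and reductive elimination at a tri-ortho-substituted axis, and the ester tolerates the organozinc.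

Step 8
Reactants: 14 2,6-dimethyl-4H-pyran-4-one
Product: 15 heptane-2,4,6-trione
Conditions: Ba(OH)2·8H2O, H2O, rt; then aq. HCl, 0 °C
Reagents that add atoms: water, O
Why: Hydrolytic ring opening of the 4-pyranone (a vinylogous ester) to the 1,3,5-triketone, which is released from its barium chelate by cold acidification and used promptly.

Step 9
Reactants: 13 biaryl methyl ester; 15 heptane-2,4,6-trione
Product: 16 1-{2-[4-(allyloxy)-2,6-bis(benzyloxy)phenyl]-4,5-bis(benzyloxy)phenyl}octane-1,3,5,7-tetraone
Conditions: 15 (2.2 equiv), LiN(i-Pr)2 (6.6 equiv), THF, 0 °C; then 13, 0 °C → rt; cold 1 M HCl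
Reagents that add atoms: none
Why: Claisen-type acylation of a polyanion: in the trilithium salt of 15 the terminal carbanion is formed last and is the most nucleophilic site, so the ester is attacked there; the excess trianion deprotonates the product, which stays as its polyenolate until the cold quench and so cannot cyclise.

Step 10
Reactants: 16 tetraketone
Product: 17 9-{2-[4-(allyloxy)-2,6-bis(benzyloxy)phenyl]-4,5-bis(benzyloxy)phenyl}-3,5,7,9-tetraoxononanoic acid
Conditions: LiN(i-Pr)2 (4.5 equiv), THF, 0 °C; CO2, −78 → 0 °C; cold aq. HCl, extraction at 0 °C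
Reagents that add atoms: carbon dioxide, O=C=O
Why: Carboxylation of the terminal carbanion of the tetralithium salt of 16; the β-keto acid is kept cold and taken on at once because it would lose CO2 on warming.

Step 11
Reactants: 17 tetraketo acid
Product: 18 methyl 9-{2-[4-(allyloxy)-2,6-bis(benzyloxy)phenyl]-4,5-bis(benzyloxy)phenyl}-3,5,7,9-tetraoxononanoate
Conditions: CH2N2 (titrated), Et2O/THF, 0 °C; AcOH quench
Reagents that add atoms: diazomethane, C=[N+]=[N-]
Why: Esterification of the carboxylic acid by diazomethane, which is much faster than O-methylation of the enolised diketone units when the reagent is titrated at 0 °C.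

Step 12
Reactants: 18 tetraketo ester
Product: 19 1-{2-[4-(allyloxy)-2,6-bis(benzyloxy)phenyl]-4,5-bis(benzyloxy)phenyl}-3-(2,4,6-trihydroxyphenyl)propane-1,3-dione
Conditions: Mg(OMe)2 (6 equiv), MeOH (anhydrous), rt → 50 °C; cold aq. HCl
Reagents that add atoms: none
Why: Magnesium methoxide converts the chain into chelated magnesium enolates; the carbon between the C5 and C7 carbonyls (chain numbering from the ester, C6) attacks the ester carbon C1, methoxide is expelled, and the resulting 2-acylcyclohexane-1,3,5-trione tautomerises at once to the aromatic 2,4,6-trihydroxyphenyl ketone. The closest known reaction type is the base-mediated Claisen cyclisation of 3,5,7-trioxo esters to acylphloroglucinols, applied here to a chain one ketide unit longer. The one ring formed is the six-membered carbocycle that becomes flavone ring A, closed in a 6-(enolendo)-exo-trig mode, and the new bond is the flavone C4a–C5 bond. No stereocentre is created. The step needs C-acylation to win over the aldol closures open to the chain (C2 onto C7, C8 onto C3, C4 onto C9). Aldol adducts form reversibly and must still dehydrate from a polyenolate, whereas the Claisen adduct loses methoxide and aromatises irreversibly, so under anhydrous alkoxide with full chelation of the ketones this channel should drain the equilibrium. The aryl ketone at C9 is hindered by the ortho aryl group, electron-rich and not enolisable toward the arene, which further disfavours the aldol closure onto it. The phloroglucinol ring of 19 is symmetric, so the pyranone closure of step 13 can use either ortho hydroxyl with the same result.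

Step 13
Reactants: 19 diketone
Product: 20 2-{2-[4-(allyloxy)-2,6-bis(benzyloxy)phenyl]-4,5-bis(benzyloxy)phenyl}-5,7-dihydroxy-4H-chromen-4-one
Conditions: TsOH·H2O (cat.), AcOH, 60 °C
Reagents that add atoms: none
Why: Acid-catalysed cyclodehydration of an ortho-hydroxyaryl 1,3-diketone, as in the last stage of a Baker–Venkataraman flavone synthesis: a phenol adds to the aryl ketone carbon and water is lost; benzyl and allyl ethers tolerate catalytic sulfonic acid at this temperature.

Step 14
Reactants: 20 dihydroxyflavone
Product: 21 2-{2-[4-(allyloxy)-2,6-bis(benzyloxy)phenyl]-4,5-bis(benzyloxy)phenyl}-5,7-bis(benzyloxy)-4H-chromen-4-one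
Conditions: BnBr, K2CO3, DMF, 70 °C
Reagents that add atoms: benzyl bromide, BrCc1ccccc1
Why: Williamson etherification; the hydrogen-bonded 5-hydroxyl needs DMF and heat. After this step the allyl-protected oxygen is the only one that differs from the rest.

Step 15
Reactants: 21 allyl ether
Product: 22 5,7-bis(benzyloxy)-2-{4,5-bis(benzyloxy)-2-[2,6-bis(benzyloxy)-4-hydroxyphenyl]phenyl}-4H-chromen-4-one
Conditions: Pd(PPh3)4 (5 mol %), morpholine, THF, rt
Reagents that add atoms: none
Why: Tsuji–Trost-type deallylation: zerovalent palladium ionises the allyl aryl ether and morpholine traps the π-allyl complex; benzyl ethers and the flavone are inert.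

Step 16
Reactants: 22 phenol
Product: 23 5,7-bis(benzyloxy)-2-{4,5-bis(benzyloxy)-2-[2,6-bis(benzyloxy)-4-hydroxy-3-iodophenyl]phenyl}-4H-chromen-4-one
Conditions: NIS (1.0 equiv), CH2Cl2, −20 → 0 °C
Reagents that add atoms: N-iodosuccinimide, O=C1CCC(=O)N1I
Why: Electrophilic iodination ortho to the free phenol, on the most electron-rich ring of 22; the two ortho positions are equivalent and the para position is the biaryl carbon, so only one mono-iodide can form.

Step 17
Reactants: 23 iodophenol
Product: 25 2-{2-[3-acetyl-2,6-bis(benzyloxy)-4-hydroxyphenyl]-4,5-bis(benzyloxy)phenyl}-5,7-bis(benzyloxy)-4H-chromen-4-one, via 1-ethoxyvinyl arene 24 (not isolated)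
Conditions: tributyl(1-ethoxyvinyl)stannane, PdCl2(PPh3)2 (5 mol %), toluene, 90 °C; then 1 M HCl, THF, rt
Reagents that add atoms: tributyl(1-ethoxyvinyl)stannane, CCCC[Sn](CCCC)(CCCC)C(=C)OCC; water, O
Why: Stille coupling with a 1-alkoxyvinyl stannane as acetyl anion equivalent, then mild acid hydrolysis of the enol ether; the ortho acetyl group is installed without a Lewis acid that could cleave benzyl ethers.

Step 18
Reactants: 25 ortho-hydroxyacetophenone
Product: 27 5,7-bis(benzyloxy)-6-{4,5-bis(benzyloxy)-2-[5,7-bis(benzyloxy)-4-oxo-4H-chromen-2-yl]phenyl}-4H-chromen-4-one, via enaminone 26 (not isolated)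
Conditions: Me2NCH(OMe)2, toluene, 95 °C; then 2 M HCl, CH2Cl2, 40 °C
Reagents that add atoms: N,N-dimethylformamide dimethyl acetal, COC(OC)N(C)C
Why: Condensation of the methyl ketone with the amide acetal gives the enaminone, and acid then promotes conjugate addition of the phenol and loss of dimethylamine (enaminone route to 2-unsubstituted chromones).

Step 19
Reactants: 27 chromone; 28 [4-(benzyloxy)phenyl]boronic acid
Product: 29 (2R)-5,7-bis(benzyloxy)-2-[4-(benzyloxy)phenyl]-6-{4,5-bis(benzyloxy)-2-[5,7-bis(benzyloxy)-4-oxo-4H-chromen-2-yl]phenyl}chroman-4-one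
Conditions: 28 (3 equiv), Pd(OCOCF3)2 (10 mol %), (S)-t-BuPyOX [(S)-4-tert-butyl-2-(pyridin-2-yl)-4,5-dihydrooxazole] (12 mol %), NH4PF6, H2O, ClCH2CH2Cl, 60 °C
Reagents that add atoms: none
Why: Catalytic asymmetric conjugate addition of an arylpalladium species (formed by transmetalation from boron) to the 2-unsubstituted chromone; C2 is set by the ligand, whose tert-butyl group is expected to direct the aryl group to the face that gives 2R, and the ligand antipode is available should the sense prove opposite. The flavone enone is β,β-disubstituted and should not react, and the near-neutral medium avoids ring opening of the flavanone.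

Step 20
Reactants: 29 heptabenzyl ether
Product: 30 (2R)-6-[2-(5,7-dihydroxy-4-oxo-4H-chromen-2-yl)-4,5-dihydroxyphenyl]-5,7-dihydroxy-2-(4-hydroxyphenyl)chroman-4-one (target)
Conditions: H2 (1 atm), Pd/C (10 wt %), THF/MeOH, rt
Reagents that add atoms: none
Why: Hydrogenolysis of all seven benzyl ethers under neutral conditions, which avoid the base-induced ring opening that would racemise C2; benzyl aryl ethers should cleave faster than the benzylic C2–O1 bond or the flavone double bond is reduced, and the reaction is stopped once hydrogen uptake ceases.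

## Compound list

1 | 2-bromoresorcinol (2-bromobenzene-1,3-diol) | Oc1cccc(O)c1Br | starting material
2 | 2-bromo-1,3-bis(tert-butyldimethylsilyloxy)benzene | CC(C)(C)[Si](C)(C)Oc1cccc(O[Si](C)(C)C(C)(C)C)c1Br | intermediate
3 | 2-[4-bromo-3,5-bis(tert-butyldimethylsilyloxy)phenyl]-4,4,5,5-tetramethyl-1,3,2-dioxaborolane | CC(C)(C)[Si](C)(C)Oc1cc(B2OC(C)(C)C(C)(C)O2)cc(O[Si](C)(C)C(C)(C)C)c1Br | intermediate (not isolated)
4 | 4-bromo-3,5-bis(tert-butyldimethylsilyloxy)phenol | CC(C)(C)[Si](C)(C)Oc1cc(O)cc(O[Si](C)(C)C(C)(C)C)c1Br | intermediate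
5 | 5-(allyloxy)-2-bromo-1,3-bis(tert-butyldimethylsilyloxy)benzene | C=CCOc1cc(O[Si](C)(C)C(C)(C)C)c(Br)c(O[Si](C)(C)C(C)(C)C)c1 | intermediate
6 | 5-(allyloxy)-2-bromobenzene-1,3-diol (formed as its dipotassium salt) | C=CCOc1cc(O)c(Br)c(O)c1 | intermediate (not isolated)
7 | 5-(allyloxy)-1,3-bis(benzyloxy)-2-bromobenzene | C=CCOc1cc(OCc2ccccc2)c(Br)c(OCc2ccccc2)c1 | intermediate
8 | methyl 3,4-dihydroxybenzoate | COC(=O)c1ccc(O)c(O)c1 | starting material
9 | methyl 3,4-bis(benzyloxy)benzoate | COC(=O)c1ccc(OCc2ccccc2)c(OCc2ccccc2)c1 | intermediate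
10 | methyl 4,5-bis(benzyloxy)-2-bromobenzoate | COC(=O)c1cc(OCc2ccccc2)c(OCc2ccccc2)cc1Br | intermediate
11 | [4-(allyloxy)-2,6-bis(benzyloxy)phenyl]lithium | [Li]c1c(OCc2ccccc2)cc(OCC=C)cc1OCc1ccccc1 | intermediate (not isolated)
12 | [4-(allyloxy)-2,6-bis(benzyloxy)phenyl]zinc chloride | Cl[Zn]c1c(OCc2ccccc2)cc(OCC=C)cc1OCc1ccccc1 | intermediate (not isolated)
13 | methyl 2-[4-(allyloxy)-2,6-bis(benzyloxy)phenyl]-4,5-bis(benzyloxy)benzoate | COC(=O)c1cc(OCc2ccccc2)c(OCc2ccccc2)cc1-c1c(OCc2ccccc2)cc(OCC=C)cc1OCc1ccccc1 | intermediate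
14 | 2,6-dimethyl-4H-pyran-4-one | Cc1cc(=O)cc(C)o1 | starting material
15 | heptane-2,4,6-trione | CC(=O)CC(=O)CC(=O)C | intermediate
16 | 1-{2-[4-(allyloxy)-2,6-bis(benzyloxy)phenyl]-4,5-bis(benzyloxy)phenyl}octane-1,3,5,7-tetraone | CC(=O)CC(=O)CC(=O)CC(=O)c1cc(OCc2ccccc2)c(OCc2ccccc2)cc1-c1c(OCc2ccccc2)cc(OCC=C)cc1OCc1ccccc1 | intermediate
17 | 9-{2-[4-(allyloxy)-2,6-bis(benzyloxy)phenyl]-4,5-bis(benzyloxy)phenyl}-3,5,7,9-tetraoxononanoic acid | OC(=O)CC(=O)CC(=O)CC(=O)CC(=O)c1cc(OCc2ccccc2)c(OCc2ccccc2)cc1-c1c(OCc2ccccc2)cc(OCC=C)cc1OCc1ccccc1 | intermediate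
18 | methyl 9-{2-[4-(allyloxy)-2,6-bis(benzyloxy)phenyl]-4,5-bis(benzyloxy)phenyl}-3,5,7,9-tetraoxononanoate | COC(=O)CC(=O)CC(=O)CC(=O)CC(=O)c1cc(OCc2ccccc2)c(OCc2ccccc2)cc1-c1c(OCc2ccccc2)cc(OCC=C)cc1OCc1ccccc1 | intermediate
19 | 1-{2-[4-(allyloxy)-2,6-bis(benzyloxy)phenyl]-4,5-bis(benzyloxy)phenyl}-3-(2,4,6-trihydroxyphenyl)propane-1,3-dione | O=C(CC(=O)c1c(O)cc(O)cc1O)c1cc(OCc2ccccc2)c(OCc2ccccc2)cc1-c1c(OCc2ccccc2)cc(OCC=C)cc1OCc1ccccc1 | intermediate
20 | 2-{2-[4-(allyloxy)-2,6-bis(benzyloxy)phenyl]-4,5-bis(benzyloxy)phenyl}-5,7-dihydroxy-4H-chromen-4-one | O=c1cc(-c2cc(OCc3ccccc3)c(OCc3ccccc3)cc2-c2c(OCc3ccccc3)cc(OCC=C)cc2OCc2ccccc2)oc2cc(O)cc(O)c12 | intermediate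
21 | 2-{2-[4-(allyloxy)-2,6-bis(benzyloxy)phenyl]-4,5-bis(benzyloxy)phenyl}-5,7-bis(benzyloxy)-4H-chromen-4-one | O=c1cc(-c2cc(OCc3ccccc3)c(OCc3ccccc3)cc2-c2c(OCc3ccccc3)cc(OCC=C)cc2OCc2ccccc2)oc2cc(OCc3ccccc3)cc(OCc3ccccc3)c12 | intermediate
22 | 5,7-bis(benzyloxy)-2-{4,5-bis(benzyloxy)-2-[2,6-bis(benzyloxy)-4-hydroxyphenyl]phenyl}-4H-chromen-4-one | O=c1cc(-c2cc(OCc3ccccc3)c(OCc3ccccc3)cc2-c2c(OCc3ccccc3)cc(O)cc2OCc2ccccc2)oc2cc(OCc3ccccc3)cc(OCc3ccccc3)c12 | intermediate
23 | 5,7-bis(benzyloxy)-2-{4,5-bis(benzyloxy)-2-[2,6-bis(benzyloxy)-4-hydroxy-3-iodophenyl]phenyl}-4H-chromen-4-one | O=c1cc(-c2cc(OCc3ccccc3)c(OCc3ccccc3)cc2-c2c(OCc3ccccc3)cc(O)c(I)c2OCc2ccccc2)oc2cc(OCc3ccccc3)cc(OCc3ccccc3)c12 | intermediate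
24 | 5,7-bis(benzyloxy)-2-{4,5-bis(benzyloxy)-2-[2,6-bis(benzyloxy)-3-(1-ethoxyvinyl)-4-hydroxyphenyl]phenyl}-4H-chromen-4-one | O=c1cc(-c2cc(OCc3ccccc3)c(OCc3ccccc3)cc2-c2c(OCc3ccccc3)cc(O)c(C(=C)OCC)c2OCc2ccccc2)oc2cc(OCc3ccccc3)cc(OCc3ccccc3)c12 | intermediate (not isolated)
25 | 2-{2-[3-acetyl-2,6-bis(benzyloxy)-4-hydroxyphenyl]-4,5-bis(benzyloxy)phenyl}-5,7-bis(benzyloxy)-4H-chromen-4-one | O=c1cc(-c2cc(OCc3ccccc3)c(OCc3ccccc3)cc2-c2c(OCc3ccccc3)cc(O)c(C(C)=O)c2OCc2ccccc2)oc2cc(OCc3ccccc3)cc(OCc3ccccc3)c12 | intermediate
26 | 5,7-bis(benzyloxy)-2-(4,5-bis(benzyloxy)-2-{2,6-bis(benzyloxy)-3-[(E)-3-(dimethylamino)acryloyl]-4-hydroxyphenyl}phenyl)-4H-chromen-4-one | O=c1cc(-c2cc(OCc3ccccc3)c(OCc3ccccc3)cc2-c2c(OCc3ccccc3)cc(O)c(C(=O)/C=C/N(C)C)c2OCc2ccccc2)oc2cc(OCc3ccccc3)cc(OCc3ccccc3)c12 | intermediate (not isolated)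
27 | 5,7-bis(benzyloxy)-6-{4,5-bis(benzyloxy)-2-[5,7-bis(benzyloxy)-4-oxo-4H-chromen-2-yl]phenyl}-4H-chromen-4-one | O=c1ccoc2cc(OCc3ccccc3)c(-c3cc(OCc4ccccc4)c(OCc4ccccc4)cc3-c3cc(=O)c4c(OCc5ccccc5)cc(OCc5ccccc5)cc4o3)c(OCc3ccccc3)c12 | intermediate
28 | [4-(benzyloxy)phenyl]boronic acid | OB(O)c1ccc(OCc2ccccc2)cc1 | starting material
29 | (2R)-5,7-bis(benzyloxy)-2-[4-(benzyloxy)phenyl]-6-{4,5-bis(benzyloxy)-2-[5,7-bis(benzyloxy)-4-oxo-4H-chromen-2-yl]phenyl}chroman-4-one | O=C1C[C@H](c2ccc(OCc3ccccc3)cc2)Oc2cc(OCc3ccccc3)c(-c3cc(OCc4ccccc4)c(OCc4ccccc4)cc3-c3cc(=O)c4c(OCc5ccccc5)cc(OCc5ccccc5)cc4o3)c(OCc3ccccc3)c21 | intermediate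
30 | (2R)-6-[2-(5,7-dihydroxy-4-oxo-4H-chromen-2-yl)-4,5-dihydroxyphenyl]-5,7-dihydroxy-2-(4-hydroxyphenyl)chroman-4-one | O=C1C[C@H](c2ccc(O)cc2)Oc2cc(O)c(-c3cc(O)c(O)cc3-c3cc(=O)c4c(O)cc(O)cc4o3)c(O)c21 | target

## Step count and least certain steps

Total step count: 20. Longest linear sequence: 17 steps (steps 1 to 4, 7, 9 to 20).

**Step 12 (key step).** The chain may fold through an aldol closure instead of the Claisen closure, or methoxide may cleave a β-diketone unit by retro-Claisen fragmentation, because several enolisable positions and electrophilic carbonyls compete. The fallback abandons the folding and builds the diketone by acyl transfer. It sets out from 13: saponification (KOH, aqueous dioxane, heat) should give 2-[4-(allyloxy)-2,6-bis(benzyloxy)phenyl]-4,5-bis(benzyloxy)benzoic acid F1. Conversion to the acid chloride and acylation of 1-[2,4-bis(benzyloxy)-6-hydroxyphenyl]ethanone F2 (pyridine, DMAP) gives the aryl ester F3. Baker–Venkataraman rearrangement (KOH, pyridine, 50 °C) gives 1-{2-[4-(allyloxy)-2,6-bis(benzyloxy)phenyl]-4,5-bis(benzyloxy)phenyl}-3-[2,4-bis(benzyloxy)-6-hydroxyphenyl]propane-1,3-dione F4. Cyclodehydration as in step 13 then delivers 21, where the route is rejoined.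

**Step 9.** Acylation may be slow because the ester is electron-rich and shielded by the ortho aryl group, so that the trianion self-condenses; the tetraketone may also cyclise during work-up. The fallback replaces the ester by an aldehyde and the acylation by an aldol addition followed by oxidation. It sets out from 13: reduction (LiAlH4, THF, 0 °C) gives {2-[4-(allyloxy)-2,6-bis(benzyloxy)phenyl]-4,5-bis(benzyloxy)phenyl}methanol F5, and MnO2 oxidation gives the aldehyde F6. Addition of the trilithium salt of 15 gives 8-aryl-8-hydroxyoctane-2,4,6-trione F7, and oxidation of the β-hydroxy ketone with 2-iodoxybenzoic acid in DMSO returns to 16.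

**Step 10.** Deprotonation to the tetraanion may be incomplete, or the β-keto acid may lose CO2 or lactonise during isolation. The fallback avoids the free acid: it sets out from 16, and the same tetralithium salt is acylated at its terminal carbon with dimethyl carbonate (THF, 0 °C → rt), which should give ester 18 directly and bypass 17.

**Step 7.** The allyl group may be lost through π-allyl formation at zerovalent palladium with aryl transfer from zinc, or the coupling may stall at the tri-ortho-substituted axis. The fallback changes the organometallic partner. It sets out from 7: the aryllithium 11 is quenched with B(Oi-Pr)3 and hydrolysed to [4-(allyloxy)-2,6-bis(benzyloxy)phenyl]boronic acid F8, which is coupled with 10 in a Suzuki–Miyaura reaction (Pd(OAc)2, SPhos, K3PO4, THF/H2O, rt to 40 °C) to return to 13.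

**Step 16.** Iodination may go on to the second ortho position, or touch ring A of the flavone, since the mono-iodide is still an activated phenol. The fallback transfers exactly one acyl group intramolecularly. It sets out from 22: acetylation (Ac2O, pyridine) gives the aryl acetate F9, and a Fries rearrangement (Sc(OTf)3 cat., toluene, 100 °C) should deliver 25 directly, bypassing 23 and 24. The risk there is loss of benzyl ethers under Lewis acid.

**Step 19.** Conversion may be low because the 5,7-dialkoxychromone is electron-rich, facial selectivity may be poor or of the opposite sense, and the product may open to the chalcone. The fallback forms the C2–O1 bond instead of the C2–aryl bond. It sets out from 25: Claisen–Schmidt condensation with 4-(benzyloxy)benzaldehyde (KOH, EtOH/THF) gives the 2'-hydroxychalcone F10. Enantioselective intramolecular oxa-Michael addition with a quinine-derived bifunctional thiourea catalyst, if necessary completed by crystallisation, returns to 29.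

## Further compounds

F1 | step 12 | 2-[4-(allyloxy)-2,6-bis(benzyloxy)phenyl]-4,5-bis(benzyloxy)benzoic acid | OC(=O)c1cc(OCc2ccccc2)c(OCc2ccccc2)cc1-c1c(OCc2ccccc2)cc(OCC=C)cc1OCc1ccccc1
F2 | step 12 | 1-[2,4-bis(benzyloxy)-6-hydroxyphenyl]ethanone | CC(=O)c1c(O)cc(OCc2ccccc2)cc1OCc1ccccc1
F3 | step 12 | 2-acetyl-3,5-bis(benzyloxy)phenyl 2-[4-(allyloxy)-2,6-bis(benzyloxy)phenyl]-4,5-bis(benzyloxy)benzoate | CC(=O)c1c(OC(=O)c2cc(OCc3ccccc3)c(OCc3ccccc3)cc2-c2c(OCc3ccccc3)cc(OCC=C)cc2OCc2ccccc2)cc(OCc2ccccc2)cc1OCc1ccccc1
F4 | step 12 | 1-{2-[4-(allyloxy)-2,6-bis(benzyloxy)phenyl]-4,5-bis(benzyloxy)phenyl}-3-[2,4-bis(benzyloxy)-6-hydroxyphenyl]propane-1,3-dione | O=C(CC(=O)c1c(O)cc(OCc2ccccc2)cc1OCc1ccccc1)c1cc(OCc2ccccc2)c(OCc2ccccc2)cc1-c1c(OCc2ccccc2)cc(OCC=C)cc1OCc1ccccc1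
F5 | step 9 | {2-[4-(allyloxy)-2,6-bis(benzyloxy)phenyl]-4,5-bis(benzyloxy)phenyl}methanol | OCc1cc(OCc2ccccc2)c(OCc2ccccc2)cc1-c1c(OCc2ccccc2)cc(OCC=C)cc1OCc1ccccc1
F6 | step 9 | 2-[4-(allyloxy)-2,6-bis(benzyloxy)phenyl]-4,5-bis(benzyloxy)benzaldehyde | O=Cc1cc(OCc2ccccc2)c(OCc2ccccc2)cc1-c1c(OCc2ccccc2)cc(OCC=C)cc1OCc1ccccc1
F7 | step 9 | 8-{2-[4-(allyloxy)-2,6-bis(benzyloxy)phenyl]-4,5-bis(benzyloxy)phenyl}-8-hydroxyoctane-2,4,6-trione (racemic) | CC(=O)CC(=O)CC(=O)CC(O)c1cc(OCc2ccccc2)c(OCc2ccccc2)cc1-c1c(OCc2ccccc2)cc(OCC=C)cc1OCc1ccccc1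
F0 | step 10 | none | none
F8 | step 7 | [4-(allyloxy)-2,6-bis(benzyloxy)phenyl]boronic acid | OB(O)c1c(OCc2ccccc2)cc(OCC=C)cc1OCc1ccccc1
F9 | step 16 | 4-{4,5-bis(benzyloxy)-2-[5,7-bis(benzyloxy)-4-oxo-4H-chromen-2-yl]phenyl}-3,5-bis(benzyloxy)phenyl acetate | CC(=O)Oc1cc(OCc2ccccc2)c(-c2cc(OCc3ccccc3)c(OCc3ccccc3)cc2-c2cc(=O)c3c(OCc4ccccc4)cc(OCc4ccccc4)cc3o2)c(OCc2ccccc2)c1
F10 | step 19 | 5,7-bis(benzyloxy)-2-[4,5-bis(benzyloxy)-2-(2,6-bis(benzyloxy)-3-{(E)-3-[4-(benzyloxy)phenyl]acryloyl}-4-hydroxyphenyl)phenyl]-4H-chromen-4-one | O=c1cc(-c2cc(OCc3ccccc3)c(OCc3ccccc3)cc2-c2c(OCc3ccccc3)cc(O)c(C(=O)/C=C/c3ccc(OCc4ccccc4)cc3)c2OCc2ccccc2)oc2cc(OCc3ccccc3)cc(OCc3ccccc3)c12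
A1 | alternative 1 | 4,5-bis(benzyloxy)-2-[2,6-bis(benzyloxy)-4-(triisopropylsilyloxy)phenyl]benzoic acid | OC(=O)c1cc(OCc2ccccc2)c(OCc2ccccc2)cc1-c1c(OCc2ccccc2)cc(O[Si](C(C)C)(C(C)C)C(C)C)cc1OCc1ccccc1
A2 | alternative 1 | 1,2-bis(benzyloxy)-4,5-dibromobenzene | Brc1cc(OCc2ccccc2)c(OCc2ccccc2)cc1Br
A3 | alternative 1 | [2,6-bis(benzyloxy)-4-(triisopropylsilyloxy)phenyl]magnesium bromide | Br[Mg]c1c(OCc2ccccc2)cc(O[Si](C(C)C)(C(C)C)C(C)C)cc1OCc1ccccc1
A4 | alternative 2 | benzyl 4-[(2R)-5,7-bis(benzyloxy)-6-{4,5-bis(benzyloxy)-2-[5,7-bis(benzyloxy)-4-oxo-4H-chromen-2-yl]phenyl}-4-oxochroman-2-yl]phenyl carbonate | O=C1C[C@H](c2ccc(OC(=O)OCc3ccccc3)cc2)Oc2cc(OCc3ccccc3)c(-c3cc(OCc4ccccc4)c(OCc4ccccc4)cc3-c3cc(=O)c4c(OCc5ccccc5)cc(OCc5ccccc5)cc4o3)c(OCc3ccccc3)c21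
A5 | alternative 2 | (3R)-3-(3,5-bis(benzyloxy)-4-{4,5-bis(benzyloxy)-2-[5,7-bis(benzyloxy)-4-oxo-4H-chromen-2-yl]phenyl}phenoxy)-3-{4-[(benzyloxycarbonyl)oxy]phenyl}propanoic acid | OC(=O)C[C@H](c1ccc(OC(=O)OCc2ccccc2)cc1)Oc1cc(OCc2ccccc2)c(-c2cc(OCc3ccccc3)c(OCc3ccccc3)cc2-c2cc(=O)c3c(OCc4ccccc4)cc(OCc4ccccc4)cc3o2)c(OCc2ccccc2)c1
A6 | alternative 3 | 2-{2-[4-(allyloxy)-2-(benzyloxy)-6-hydroxyphenyl]-4,5-bis(benzyloxy)phenyl}-5,7-bis(benzyloxy)-4H-chromen-4-one | O=c1cc(-c2cc(OCc3ccccc3)c(OCc3ccccc3)cc2-c2c(O)cc(OCC=C)cc2OCc2ccccc2)oc2cc(OCc3ccccc3)cc(OCc3ccccc3)c12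
A7 | alternative 3 | 3-(allyloxy)-1,8,9-tris(benzyloxy)-6H-benzo[c]chromen-6-one | O=C1Oc2cc(OCC=C)cc(OCc3ccccc3)c2-c2cc(OCc3ccccc3)c(OCc3ccccc3)cc12
A8 | alternative 3 | 1-[2,4-bis(benzyloxy)-6-hydroxyphenyl]ethanone | CC(=O)c1c(O)cc(OCc2ccccc2)cc1OCc1ccccc1
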